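**Retrosynthetic overview**

- The strategy rests on the one ring, the 1,2-dioxolane O1–O2–C3–C4–C5. Both peroxide carbons are fully substituted and sit 1,3 across the C4 methylene. C3 (methyl plus two-carbon ester arm) is the carbonyl carbon of a 4-oxygenated butan-2-one, and C4–C5 (methyl plus C15 chain) is the C=C of a 2-methylalk-1-ene.
- Key disconnection: C3–C4 and O1–C5 are made in one operation by adding the chain alkene to the silylperoxycarbenium ion of the butanone unit (arm as TBS ether, chain end as TBDPS ether). This is the only ring-forming step and it comes first.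
- The annulation is racemic and hardly diastereoselective. The trans isomer is isolated, the arm alcohol is unmasked and resolved as (1S)-camphanates, and the camphanate then protects the arm.
- The chain is built after the ring, because a diene would compete for the cation: C7' alcohol to aldehyde, two-carbon Wittig to the E-enal, then Julia–Kocienski olefination with a (Z)-hex-3-enyl tetrazolyl sulfone to the 7E,9E,12Z triene.
- The arm is finished last (camphanate off, CH2CH2OH to CH2CHO to CH2CO2H to CH2CO2Me), so that the β-peroxy ester never meets a strong base.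

Key step: step 8

Remark on conventions: the ring is numbered O1–O2–C3–C4–C5 throughout, with C3 carrying the arm and C5 the chain. Racemic compounds are drawn as the enantiomer that is carried on. The C3 descriptor changes from S to R in step 16 only because the CIP priority of the arm rises; the spatial arrangement is unchanged. Compounds 1, 6, 8, 10, 20 and (1S)-(−)-camphanic chloride are taken as commercial.

**Route**

Step 1
Reactants: 1 3-methylbut-3-en-1-ol
Product: 2 tert-butyldimethyl[(3-methylbut-3-en-1-yl)oxy]silane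
Conditions: TBSCl, imidazole, CH2Cl2, 0 °C → rt
Reagents that add atoms: tert-butyldimethylsilyl chloride, CC(C)(C)[Si](C)(C)Cl
Why: Imidazole-promoted O-silylation of a primary alcohol; the TBS ether is chosen because it can later be cleaved in the presence of a TBDPS ether.

Step 2
Reactants: 2 tert-butyldimethyl[(3-methylbut-3-en-1-yl)oxy]silane
Product: 4 tert-butyl(3-hydroperoxy-3-methoxybutoxy)dimethylsilane (racemic), via carbonyl oxide 3 (not isolated)
Conditions: O3, CH2Cl2/MeOH, −78 °C; N2 purge, no reductive work-up, concentrate cold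
Reagents that add atoms: ozone, [O-][O+]=O; methanol, CO
Why: Criegee ozonolysis of a 1,1-disubstituted alkene splits the primary ozonide into formaldehyde and the more substituted carbonyl oxide 3, which methanol traps as the α-methoxy hydroperoxide.

Step 3
Reactants: 4 tert-butyl(3-hydroperoxy-3-methoxybutoxy)dimethylsilane
Product: 5 tert-butyl{3-methoxy-3-[(triethylsilyl)peroxy]butoxy}dimethylsilane (racemic)
Conditions: Et3SiCl, imidazole, DMF, 0 °C
Reagents that add atoms: chlorotriethylsilane, CC[Si](Cl)(CC)CC
Why: O-silylation of the hydroperoxide under mild base gives the triethylsilyl peroxyketal, whose stereocentre is of no consequence because it is ionised in step 8.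

Step 4
Reactants: 6 6-bromohexan-1-ol
Product: 7 [(6-bromohexyl)oxy](tert-butyl)diphenylsilane
Conditions: TBDPSCl, imidazole, CH2Cl2, rt
Reagents that add atoms: tert-butyldiphenylsilyl chloride, CC(C)(C)[Si](Cl)(c1ccccc1)c1ccccc1
Why: Standard silylation; the TBDPS ether is inert to Grignard reagents and to SnCl4 at low temperature and outlasts the acid that later removes the TBS group.

Step 5
Reactants: 7 [(6-bromohexyl)oxy](tert-butyl)diphenylsilane; 8 2-methylallylmagnesium chloride
Product: 9 tert-butyl[(8-methylnon-8-en-1-yl)oxy]diphenylsilane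
Conditions: Li2CuCl4 (3 mol %), THF, −20 °C → rt
Reagents that add atoms: none
Why: Copper-catalysed cross-coupling of a Grignard reagent with a primary alkyl bromide (Kochi-type coupling); the symmetrical methallyl unit cannot give regioisomers.

Step 6
Reactants: 10 (3Z)-hex-3-en-1-ol
Product: 11 5-[(3Z)-hex-3-en-1-ylsulfanyl]-1-phenyl-1H-tetrazole
Conditions: 1-phenyl-1H-tetrazole-5-thiol, PPh3, DIAD, THF, 0 °C → rt
Reagents that add atoms: 1-phenyl-1H-tetrazole-5-thiol, Sc1nnnn1-c1ccccc1
Why: Mitsunobu thioetherification of a primary alcohol with an acidic thiol; the Z alkene is not touched.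

Step 7
Reactants: 11 5-[(3Z)-hex-3-en-1-ylsulfanyl]-1-phenyl-1H-tetrazole
Product: 12 5-[(3Z)-hex-3-en-1-ylsulfonyl]-1-phenyl-1H-tetrazole
Conditions: (NH4)6Mo7O24·4H2O (10 mol %), 30% aq. H2O2, EtOH, 0 °C → rt
Reagents that add atoms: hydrogen peroxide, OO
Why: Molybdate-catalysed oxidation of sulfide to sulfone, which is much faster than epoxidation of an unactivated cis-alkene.

Step 8
Reactants: 5 tert-butyl{3-methoxy-3-[(triethylsilyl)peroxy]butoxy}dimethylsilane; 9 tert-butyl[(8-methylnon-8-en-1-yl)oxy]diphenylsilane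
Product: 15 (3S*,5S*)-3-{2-[(tert-butyldimethylsilyl)oxy]ethyl}-5-{7-[(tert-butyldiphenylsilyl)oxy]heptyl}-3,5-dimethyl-1,2-dioxolane (racemic; arm trans to chain), via silylperoxycarbenium ion 13 (not isolated), via tertiary C5 carbocation 14 (not isolated)
Conditions: SnCl4 (1.0 equiv), CH2Cl2, −78 °C; aq. NaHCO3 quench at −78 °C; chromatography
Reagents that add atoms: none
Why: SnCl4 removes methoxide from 5 to give ion 13 at C3, the CH2 terminus of 9 adds to it (C3–C4) to give the tertiary cation 14 at C5, and the silylated peroxide oxygen captures that cation (O1–C5) with loss of the triethylsilyl group as Et3SiOMe. The closest known reaction type is the Lewis-acid [3+2] annulation of triethylsilyl peroxyketals with 1,1-disubstituted alkenes to 3,3,5,5-tetrasubstituted 1,2-dioxolanes. The one ring (O1–O2–C3–C4–C5) closes by intramolecular capture of the C5 cation by O1 through a five-membered transition state, as the second bond of a stepwise cationic annulation. C3 is created when the alkene attacks either face of the planar ion 13, with no bias and therefore racemic, and C5 is fixed in the ring closure, where only the small size difference between methyl and a CH2-chain on both carbons decides cis against trans. The step needs regioselectivity, which the 1,1-disubstituted alkene secures by placing the cation on the tertiary carbon, and chemoselectivity, which is secured by carrying both oxygens as silyl ethers (no carbonyl near the ion) and by leaving the diene for later. Diastereoselectivity is not secured, so a cis/trans mixture with at best a modest excess of the trans isomer is expected; the cis isomer is removed by chromatography here or after step 9, and the absolute configuration is settled in step 10.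

Step 9
Reactants: 15 racemic trans-dioxolane bis-silyl ether
Product: 16 2-[(3S*,5S*)-5-{7-[(tert-butyldiphenylsilyl)oxy]heptyl}-3,5-dimethyl-1,2-dioxolan-3-yl]ethan-1-ol (racemic)
Conditions: PPTS (0.2 equiv), MeOH, rt; chromatographic removal of residual cis isomer
Reagents that add atoms: none
Why: Acid-catalysed methanolysis cleaves the primary TBS ether far faster than the TBDPS ether, the fully substituted dialkyl peroxide tolerates mild acid, and the free hydroxyl should make the cis/trans separation easier.

Step 10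
Reactants: 16 racemic trans arm alcohol
Product: 17 2-[(3S,5S)-5-{7-[(tert-butyldiphenylsilyl)oxy]heptyl}-3,5-dimethyl-1,2-dioxolan-3-yl]ethyl (1S,4R)-4,7,7-trimethyl-3-oxo-2-oxabicyclo[2.2.1]heptane-1-carboxylate
Conditions: (1S)-(−)-camphanic chloride, Et3N, DMAP (cat.), CH2Cl2, 0 °C → rt; preparative HPLC on silica (or crystallisation) of the two esters
Reagents that add atoms: (1S)-(−)-camphanic chloride, ClC(=O)[C@@]12CC[C@@](C)(C(=O)O1)C2(C)C
Why: DMAP-catalysed acylation turns the racemate into two diastereomeric esters (classical resolution through covalent diastereomers); no new stereocentre is formed, the (3S,5S) ester is selected (configuration to be secured by X-ray analysis against the known camphanate centres), and the ester, which has no α-hydrogen, stays on as the arm protecting group.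

Step 11
Reactants: 17 (3S,5S)-camphanate TBDPS ether
Product: 18 2-[(3S,5S)-5-(7-hydroxyheptyl)-3,5-dimethyl-1,2-dioxolan-3-yl]ethyl (1S,4R)-camphanate
Conditions: HF·pyridine, pyridine, THF, 0 °C → rt
Reagents that add atoms: none
Why: Fluoride-mediated desilylation driven by the Si–F bond; buffered HF leaves the ester, the lactone and the peroxide intact.

Step 12
Reactants: 18 chain alcohol
Product: 19 2-[(3S,5S)-3,5-dimethyl-5-(7-oxoheptyl)-1,2-dioxolan-3-yl]ethyl (1S,4R)-camphanate
Conditions: Dess–Martin periodinane, NaHCO3, CH2Cl2, 0 °C → rt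
Reagents that add atoms: none
Why: Dess–Martin oxidation of a primary alcohol stops at the aldehyde and does not affect esters or the dialkyl peroxide.

Step 13
Reactants: 19 chain aldehyde; 20 (triphenylphosphoranylidene)acetaldehyde
Product: 21 2-[(3S,5S)-3,5-dimethyl-5-[(7E)-9-oxonon-7-en-1-yl]-1,2-dioxolan-3-yl]ethyl (1S,4R)-camphanate
Conditions: toluene, 70 °C
Reagents that add atoms: none
Why: Wittig reaction with a stabilised formylmethylene ylide adds two carbons and should give the E-enal (7E); it is neutral and does not disturb ester or peroxide.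

Step 14
Reactants: 21 E-enal; 12 5-[(3Z)-hex-3-en-1-ylsulfonyl]-1-phenyl-1H-tetrazole
Product: 23 2-[(3S,5S)-3,5-dimethyl-5-[(7E,9E,12Z)-pentadeca-7,9,12-trien-1-yl]-1,2-dioxolan-3-yl]ethyl (1S,4R)-camphanate, via potassium sulfonyl carbanion 22 (not isolated)
Conditions: 12, KN(SiMe3)2, DME, −60 °C, 20 min; then 21, −60 °C → rt; aq. NH4Cl
Reagents that add atoms: none
Why: Julia–Kocienski olefination, in which carbanion 22 adds to the enal and Smiles rearrangement with loss of SO2 and the tetrazololate forms C9=C10, expected E for a phenyltetrazolyl sulfone with potassium in DME; the sulfone is metalated first so that the base meets neither the enal nor the ester, and the 7E and 12Z alkenes are carried through unchanged.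

Step 15
Reactants: 23 triene camphanate
Product: 24 2-[(3S,5S)-3,5-dimethyl-5-[(7E,9E,12Z)-pentadeca-7,9,12-trien-1-yl]-1,2-dioxolan-3-yl]ethan-1-ol
Conditions: K2CO3, MeOH/THF, rt
Reagents that add atoms: none
Why: Base-catalysed methanolysis (transesterification) frees the arm alcohol; the dioxolane has no α-hydrogen for Kornblum–DeLaMare cleavage and no β-carbonyl yet, and carbonate leaves the triene alone.

Step 16
Reactants: 24 triene arm alcohol
Product: 25 2-[(3R,5S)-3,5-dimethyl-5-[(7E,9E,12Z)-pentadeca-7,9,12-trien-1-yl]-1,2-dioxolan-3-yl]acetaldehyde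
Conditions: Dess–Martin periodinane, NaHCO3, CH2Cl2, 0 °C; used at once
Reagents that add atoms: none
Why: Dess–Martin oxidation under bicarbonate buffer gives the β-peroxy aldehyde without strong acid or base, which matters because enolisation would open the ring by retro-oxa-Michael loss of the peroxide.

Step 17
Reactants: 25 β-peroxy aldehyde
Product: 26 2-[(3R,5S)-3,5-dimethyl-5-[(7E,9E,12Z)-pentadeca-7,9,12-trien-1-yl]-1,2-dioxolan-3-yl]acetic acid
Conditions: NaClO2, NaH2PO4, 2-methylbut-2-ene (excess), t-BuOH/H2O, 0 °C → rt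
Reagents that add atoms: sodium chlorite, [Na+].[O-]Cl=O
Why: Pinnick oxidation converts the aldehyde into the acid under weakly acidic buffer, with excess 2-methylbut-2-ene trapping hypochlorous acid before it can attack the triene.

Step 18
Reactants: 26 dioxolane acetic acid
Product: 27 methyl 2-[(3R,5S)-3,5-dimethyl-5-[(7E,9E,12Z)-pentadeca-7,9,12-trien-1-yl]-1,2-dioxolan-3-yl]acetate (target)
Conditions: Me3SiCHN2, toluene/MeOH, 0 °C
Reagents that add atoms: trimethylsilyldiazomethane, C[Si](C)(C)C=[N+]=[N-]
Why: Methyl esterification with trimethylsilyldiazomethane in methanol is neutral, so the β-peroxy ester is formed without base and C3 cannot be scrambled by ring opening and reclosure.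

**Compound list**

1 | 3-methylbut-3-en-1-ol | C=C(C)CCO | starting material
2 | tert-butyldimethyl[(3-methylbut-3-en-1-yl)oxy]silane | C=C(C)CCO[Si](C)(C)C(C)(C)C | intermediate
3 | carbonyl oxide of 4-[(tert-butyldimethylsilyl)oxy]butan-2-one | CC(CCO[Si](C)(C)C(C)(C)C)=[O+][O-] | intermediate (not isolated)
4 | tert-butyl(3-hydroperoxy-3-methoxybutoxy)dimethylsilane (racemic) | CC(OC)(OO)CCO[Si](C)(C)C(C)(C)C | intermediate
5 | tert-butyl{3-methoxy-3-[(triethylsilyl)peroxy]butoxy}dimethylsilane (racemic) | CC(OC)(OO[Si](CC)(CC)CC)CCO[Si](C)(C)C(C)(C)C | intermediate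
6 | 6-bromohexan-1-ol | OCCCCCCBr | starting material
7 | [(6-bromohexyl)oxy](tert-butyl)diphenylsilane | BrCCCCCCO[Si](c1ccccc1)(c1ccccc1)C(C)(C)C | intermediate
8 | 2-methylallylmagnesium chloride | C=C(C)C[Mg]Cl | starting material
9 | tert-butyl[(8-methylnon-8-en-1-yl)oxy]diphenylsilane | C=C(C)CCCCCCCO[Si](c1ccccc1)(c1ccccc1)C(C)(C)C | intermediate
10 | (3Z)-hex-3-en-1-ol | CC/C=C\CCO | starting material
11 | 5-[(3Z)-hex-3-en-1-ylsulfanyl]-1-phenyl-1H-tetrazole | CC/C=C\CCSc1nnnn1-c1ccccc1 | intermediate
12 | 5-[(3Z)-hex-3-en-1-ylsulfonyl]-1-phenyl-1H-tetrazole | CC/C=C\CCS(=O)(=O)c1nnnn1-c1ccccc1 | intermediate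
13 | 4-[(tert-butyldimethylsilyl)oxy]-2-[(triethylsilyl)peroxy]butan-2-ylium (silylperoxycarbenium ion) | C[C+](CCO[Si](C)(C)C(C)(C)C)OO[Si](CC)(CC)CC | intermediate (not isolated)
14 | tertiary C5 carbocation after C3–C4 bond formation (racemic at C3) | C[C+](CCCCCCCO[Si](c1ccccc1)(c1ccccc1)C(C)(C)C)C[C@](C)(CCO[Si](C)(C)C(C)(C)C)OO[Si](CC)(CC)CC | intermediate (not isolated)
15 | (3S*,5S*)-3-{2-[(tert-butyldimethylsilyl)oxy]ethyl}-5-{7-[(tert-butyldiphenylsilyl)oxy]heptyl}-3,5-dimethyl-1,2-dioxolane (racemic, arm trans to chain) | CC(C)(C)[Si](c1ccccc1)(c1ccccc1)OCCCCCCC[C@@]2(C)C[C@](C)(CCO[Si](C)(C)C(C)(C)C)OO2 | intermediate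
16 | 2-[(3S*,5S*)-5-{7-[(tert-butyldiphenylsilyl)oxy]heptyl}-3,5-dimethyl-1,2-dioxolan-3-yl]ethan-1-ol (racemic) | CC(C)(C)[Si](c1ccccc1)(c1ccccc1)OCCCCCCC[C@@]2(C)C[C@](C)(CCO)OO2 | intermediate
17 | 2-[(3S,5S)-5-{7-[(tert-butyldiphenylsilyl)oxy]heptyl}-3,5-dimethyl-1,2-dioxolan-3-yl]ethyl (1S,4R)-camphanate | CC(C)(C)[Si](c1ccccc1)(c1ccccc1)OCCCCCCC[C@@]2(C)C[C@](C)(CCOC(=O)[C@@]34CC[C@@](C)(C(=O)O3)C4(C)C)OO2 | intermediate
18 | 2-[(3S,5S)-5-(7-hydroxyheptyl)-3,5-dimethyl-1,2-dioxolan-3-yl]ethyl (1S,4R)-camphanate | OCCCCCCC[C@@]1(C)C[C@](C)(CCOC(=O)[C@@]23CC[C@@](C)(C(=O)O2)C3(C)C)OO1 | intermediate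
19 | 2-[(3S,5S)-3,5-dimethyl-5-(7-oxoheptyl)-1,2-dioxolan-3-yl]ethyl (1S,4R)-camphanate | O=CCCCCCC[C@@]1(C)C[C@](C)(CCOC(=O)[C@@]23CC[C@@](C)(C(=O)O2)C3(C)C)OO1 | intermediate
20 | (triphenylphosphoranylidene)acetaldehyde | O=CC=P(c1ccccc1)(c1ccccc1)c1ccccc1 | starting material
21 | 2-[(3S,5S)-3,5-dimethyl-5-[(7E)-9-oxonon-7-en-1-yl]-1,2-dioxolan-3-yl]ethyl (1S,4R)-camphanate | O=C/C=C/CCCCCC[C@@]1(C)C[C@](C)(CCOC(=O)[C@@]23CC[C@@](C)(C(=O)O2)C3(C)C)OO1 | intermediate
22 | potassium salt of sulfone 12 (α-sulfonyl carbanion) | CC/C=C\C[CH-]S(=O)(=O)c1nnnn1-c1ccccc1.[K+] | intermediate (not isolated)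
23 | 2-[(3S,5S)-3,5-dimethyl-5-[(7E,9E,12Z)-pentadeca-7,9,12-trien-1-yl]-1,2-dioxolan-3-yl]ethyl (1S,4R)-camphanate | CC/C=C\C/C=C/C=C/CCCCCC[C@@]1(C)C[C@](C)(CCOC(=O)[C@@]23CC[C@@](C)(C(=O)O2)C3(C)C)OO1 | intermediate
24 | 2-[(3S,5S)-3,5-dimethyl-5-[(7E,9E,12Z)-pentadeca-7,9,12-trien-1-yl]-1,2-dioxolan-3-yl]ethan-1-ol | CC/C=C\C/C=C/C=C/CCCCCC[C@@]1(C)C[C@](C)(CCO)OO1 | intermediate
25 | 2-[(3R,5S)-3,5-dimethyl-5-[(7E,9E,12Z)-pentadeca-7,9,12-trien-1-yl]-1,2-dioxolan-3-yl]acetaldehyde | CC/C=C\C/C=C/C=C/CCCCCC[C@@]1(C)C[C@](C)(CC=O)OO1 | intermediate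
26 | 2-[(3R,5S)-3,5-dimethyl-5-[(7E,9E,12Z)-pentadeca-7,9,12-trien-1-yl]-1,2-dioxolan-3-yl]acetic acid | CC/C=C\C/C=C/C=C/CCCCCC[C@@]1(C)C[C@](C)(CC(=O)O)OO1 | intermediate
27 | methyl 2-[(3R,5S)-3,5-dimethyl-5-[(7E,9E,12Z)-pentadeca-7,9,12-trien-1-yl]-1,2-dioxolan-3-yl]acetate | CC/C=C\C/C=C/C=C/CCCCCC[C@@]1(C)C[C@](C)(CC(=O)OC)OO1 | target

**Step count**

Total: 18 steps. Longest linear sequence: 14 steps (steps 1–3, then 8–18).

**Steps most likely to fail**

Step 8. The cations 13 and 14 may be lost by proton elimination, chloride capture or a Criegee-type 1,2-shift before O1 closes the ring, and the ring closure may show little facial preference. The fallback sets out from 9 and 2 and comes back at 15. It reverses the roles of the two halves, so that the ring is built through C4–C5 and O2–C3. Alkene 9 is ozonised in CH2Cl2/MeOH at −78 °C to 9-[(tert-butyldiphenylsilyl)oxy]-2-methoxynonan-2-yl hydroperoxide F1. This is silylated (Et3SiCl, imidazole, DMF) to tert-butyl({8-methoxy-8-[(triethylsilyl)peroxy]nonyl}oxy)diphenylsilane F2. F2 and the homoallylic silyl ether 2 are then treated with SnCl4 in CH2Cl2 at −78 °C. The unfunctionalised peroxycarbenium ion at C5 adds the CH2 terminus of 2, and the C3 cation is captured by the peroxide oxygen. This should give the same dioxolane 15, again as a racemic cis/trans pair to be separated.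

Step 10. The two camphanates may not be discriminated on silica, since their stereogenic units lie five bonds apart. The fallback sets out from 16 and comes back at 17. The enantiomers of 16 are separated directly on a polysaccharide chiral stationary phase (amylose tris(3,5-dimethylphenylcarbamate), supercritical CO2/MeOH), with UV detection through the TBDPS group. The (3S,5S) enantiomer, 2-[(3S,5S)-5-{7-[(tert-butyldiphenylsilyl)oxy]heptyl}-3,5-dimethyl-1,2-dioxolan-3-yl]ethan-1-ol F3, is then acylated with (1S)-camphanic chloride under the conditions of step 10. The ester now serves only as a base-stable protecting group and rejoins the route at 17.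

Step 14. E selectivity at the new C9=C10 bond may erode with an enal as partner, and the metalated sulfone may attack the camphanate. The fallback sets out from 10 and 21 and comes back at 23. It forms C9=C10 by a Z-selective Wittig reaction and then corrects the geometry thermodynamically. Alcohol 10 is converted with PPh3, I2 and imidazole into (3Z)-1-iodohex-3-ene F4, and with PPh3 in refluxing MeCN into [(3Z)-hex-3-en-1-yl]triphenylphosphonium iodide F5. The ylide from F5 (NaN(SiMe3)2, THF, −78 °C) and enal 21 should give 2-[(3S,5S)-3,5-dimethyl-5-[(7E,9Z,12Z)-pentadeca-7,9,12-trien-1-yl]-1,2-dioxolan-3-yl]ethyl (1S,4R)-camphanate F6. Catalytic iodine in CH2Cl2 under ambient light then equilibrates only the conjugated diene, through reversible iodine-atom addition to an allylic radical. The isolated 12Z alkene should stay as it is, and the product is 23.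

**Further compounds**

F1 | step 8 | 9-[(tert-butyldiphenylsilyl)oxy]-2-methoxynonan-2-yl hydroperoxide (racemic) | CC(OC)(OO)CCCCCCCO[Si](c1ccccc1)(c1ccccc1)C(C)(C)C
F2 | step 8 | tert-butyl({8-methoxy-8-[(triethylsilyl)peroxy]nonyl}oxy)diphenylsilane (racemic) | CC(OC)(OO[Si](CC)(CC)CC)CCCCCCCO[Si](c1ccccc1)(c1ccccc1)C(C)(C)C
F3 | step 10 | 2-[(3S,5S)-5-{7-[(tert-butyldiphenylsilyl)oxy]heptyl}-3,5-dimethyl-1,2-dioxolan-3-yl]ethan-1-ol (single enantiomer of 16) | CC(C)(C)[Si](c1ccccc1)(c1ccccc1)OCCCCCCC[C@@]2(C)C[C@](C)(CCO)OO2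
F4 | step 14 | (3Z)-1-iodohex-3-ene | CC/C=C\CCI
F5 | step 14 | [(3Z)-hex-3-en-1-yl]triphenylphosphonium iodide | CC/C=C\CC[P+](c1ccccc1)(c1ccccc1)c1ccccc1.[I-]
F6 | step 14 | 2-[(3S,5S)-3,5-dimethyl-5-[(7E,9Z,12Z)-pentadeca-7,9,12-trien-1-yl]-1,2-dioxolan-3-yl]ethyl (1S,4R)-camphanate | CC/C=C\C/C=C\C=C\CCCCCC[C@@]1(C)C[C@](C)(CCOC(=O)[C@@]23CC[C@@](C)(C(=O)O2)C3(C)C)OO1
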